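## Structural features

The target is a cis-fused decalin. Ring A (C5, C6, C13, C22, C23, C25) carries the sec-butyl group on C5, the quaternary C6 (methyl C7 and the 3-hydroxypropanoyl chain C8–C10–C11), the C23 ketone and the tertiary carbinol C25 with methyl C26. Ring B (C13, C14, C16, C17, C21, C22) carries the C14 methyl and the tertiary carbinol C17 with its hydroxymethyl carbon C19. Of the eight stereocentres, C3, C5, C6, C13 and C14 form an unbroken chain, C22 and C25 adjoin it, and only C17 is remote. On ring B the three neighbouring substituents (C6 on C13, the methyl on C14, C23 on C22) are all cis. The fragile groups are the β-hydroxy ketone at C8 (retro-aldol, dehydration), the tertiary α-ketol (acyloin shift) and C22, which is α to the C23 ketone and can epimerise to the trans-decalin. The real difficulty is the quaternary C6 wedged between the tertiary centres C5 and C13, together with the all-cis ring B. The key step uses the acyloin pattern C23(=O)–C25(OH)(CH3) of ring A: it is the union of an aldehyde carbon on C22 with an acetyl group on C5.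

## Logic of the disconnections

35 ⇒ 33 ⇒ 32. No skeletal bond is cut; the C8 ketone and C11 hydroxyl are folded into an isoxazoline and the C17/C19 diol into an acetonide. This hides the retro-aldol-prone chain and removes C8 as a competing ketone. The forward steps must cleave the N–O bond without reducing the C23 ketone and hydrolyse the acetal without an acyloin shift.

32 ⇒ 31. The C23–C25 bond is cut because it is the acyloin bond. Ring A opens and the C25 stereocentre disappears, leaving a keto aldehyde. The forward step needs umpolung of the aldehyde only, one face of the acetyl group, and no epimerisation at C22 or C5.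

31 ⇒ 30 ⇒ 29. One carbon is added back to C23 as a glycol. The labile aldehyde is then set free last under neutral conditions, and the extra carbinol carbon is the stereocentre that the chiral pool supplies. The glycol cleavage must spare the protected C17/C19 diol.

29 ⇒ 25 + 26 ⇒ 24 ⇒ 22. The C8–C10 and O–C11 bonds are cut (nitrile oxide plus alkene), then C8=N, then C8 is traced to a propenyl group. The hydroxypropanoyl chain shrinks to a non-enolisable one-carbon aldehyde on the quaternary centre. The forward steps need a hindered nitrile oxide that adds to 26 and an oxime formation that prefers the aldehyde to the C25 ketone.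

22 ⇒ 21. The C25–C26 bond is cut, so the acetyl group becomes a carboxylic acid, which is what a Claisen rearrangement delivers. The forward step must add one methyl to a hindered carboxylate and leave C5 alone.

21 ⇒ 18 ⇒ 16 + 17. The C5–C6 bond is cut as a [3,3] shift, then the ester C–O bond. Both congested centres form in one cyclic transition state under chirality transfer from a carbinol. The molecule falls into a ring B allylic alcohol and a small acid that brings C3. The forward step needs a Z alkene, an (S) carbinol, an E-configured ketene acetal and a chair transition state.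

16 ⇒ 15 ⇒ 14 ⇒ 13. The C6–C7 bond (methyl by carbometalation), the carbinol C–H (reduction) and the C8–acyl bond (acetylide acylation) are cut. The trisubstituted alkene and its carbinol reduce to a terminal alkyne. The forward steps need syn addition with methyl on the distal carbon and a reagent-controlled reduction.

13 ⇒ 12 ⇒ 10. The alkyne carbon C8 is removed and C6 returns to a lactone carbonyl, the form in which a cycloaddition delivers it. The homologation must not epimerise C13.

10 ⇒ 9 ⇒ 7 ⇒ 6. The C17–C19 bond and the two C–O bonds are cut, which leads back to a C17 ketone. The forward steps need equatorial methylene transfer and an epoxide opening at C19 that keeps the C17–O bond.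

6 ⇒ 2 + 4 (⇒ 1, 3). The C13–C14 and C21–C22 bonds are cut as a Diels–Alder reaction. All-cis C13/C14/C22 is the endo adduct of an E diene and a cyclic dienophile, so three stereocentres come from two small pieces. The forward step needs endo addition, attack anti to the side chain of 2, and the regiochemistry dictated by the 2-silyloxy and 1-methyl groups of 4.

## Other disconnections considered

Alternative 1: The cut is C5–C6, traced back to the O–C23 bond of the bicyclic enol ether A1. On heating, A1 should undergo a Claisen rearrangement to the cis-decalin A2, closing ring A and releasing the C8 ketone. Because C6 and C23 are tied by C13–C22, the transition state must be boat-like. In its favour: ring A, the quaternary C6 and C5 arise in one uncatalysed step, the C8 chain arrives complete, and no isoxazoline is needed. On convergence and on paper step economy this alternative is the better. Against it here: A1 needs a tetrasubstituted enol ether and an E-trisubstituted alkenyl group on a defined C23 centre, both hard to make cleanly. A2 still needs dihydroxylation of C23=C25 and oxidation, so C25 depends on the facial bias of a crowded decalin with a free C8 ketone nearby. Both plans make C5–C6 by a sigmatropic shift; the chosen one uses an open chair with well-tested models and sets C25 under catalyst control.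

Alternative 2: The cuts are C13–C14 and C21–C22. The quinone A3 and the diene A4 would combine under a chiral oxazaborolidinium Lewis acid to the cis-fused enedione A5. In its favour: a catalytic enantioselective step sets C13, C14 and C22 and the ring fusion at once from two simple compounds. For ring B alone it is the better of the two, since the chosen plan uses the same cycloaddition logic with a stoichiometric chiral dienophile. Against it here: ring A arrives flat. The C6 carbonyl must become a quaternary carbon with two new C–C bonds, C5 needs the sec-butyl group with two stereocentres, and C25 needs its oxygen. The regiochemistry also relies on the Lewis acid binding the carbonyl that is vinylogous to the methyl group. The short start is paid for by a long finish; the chosen plan spends its steps where the difficulty is.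

Alternative 3: The cut is C6–C13. In the triflate A6, zerovalent palladium would insert into the enol triflate, the alkenylpalladium would add 6-exo to the acrylate methylene, and formate would reduce the neopentyl palladium to the C7 methyl, giving A7. In its favour: the quaternary carbon forms in one catalytic step with no β-hydride pathway, and C25 is set earlier as a protected tertiary alcohol. On making C6 it is the equal or the better of the chosen plan. Against it here: the face of insertion is left to the acyclic centres C5 and C25. A7 holds a tetrasubstituted C13=C22 enone, so both ring-fusion centres must later be set cis by reducing a hindered alkene beside the quaternary carbon. The C8 ester still needs extension to the hydroxypropanoyl chain. The chosen plan fixes C13 and C22 first and builds C6 against them.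

Key step: step 20

Assumption: locants are the atom positions of the target string with heteroatoms counted (C1–C8, C10, C11, C13–C17, C19, C21–C23, C25, C26), and 1, 3, 17 and 26 are bought, 1 and 17 as single enantiomers.

Step 1
Reactants: 1 (S)-5-(hydroxymethyl)furan-2(5H)-one
Product: 2 (S)-5-[(triisopropylsilyloxy)methyl]furan-2(5H)-one
Conditions: i-Pr3SiCl, imidazole, CH2Cl2, 0 °C → rt
Reagents that add atoms: triisopropylsilyl chloride, CC(C)[Si](Cl)(C(C)C)C(C)C
Why: Silylation of a primary alcohol under conditions too mild to touch the acidic γ-hydrogen; the bulky ether later shields one face of the butenolide.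

Step 2
Reactants: 3 (E)-pent-3-en-2-one
Product: 4 (E)-2-(tert-butyldimethylsilyloxy)penta-1,3-diene
Conditions: t-BuMe2SiOTf, Et3N, CH2Cl2, 0 °C
Reagents that add atoms: tert-butyldimethylsilyl trifluoromethanesulfonate, CC(C)(C)[Si](C)(C)OS(=O)(=O)C(F)(F)F
Why: Soft enolisation on the methyl side of the enone gives the 2-silyloxy diene and leaves the E-propenyl unit unchanged.

Step 3
Reactants: 2 (S)-5-[(triisopropylsilyloxy)methyl]furan-2(5H)-one; 4 (E)-2-(tert-butyldimethylsilyloxy)penta-1,3-diene
Product: 6 cis-fused keto lactone, via silyl enol ether cycloadduct 5 (not isolated)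
Conditions: toluene, BHT (cat.), 130 °C, sealed tube; then 1 M HCl, THF, 0 °C
Reagents that add atoms: none
Why: Diels–Alder reaction of a 2-silyloxydiene with a butenolide: the CH2 terminus C21 bonds to the lactone β-carbon C22 and the methyl-bearing C14 to the α-carbon C13, endo addition puts the C14 methyl cis to the lactone carbonyl C6, and the ring of the dienophile keeps C6 and the C22 branch cis. The diene adds anti to the silyloxymethyl group, so the (S) centre of 2 sets the absolute configuration of C13, C14 and C22; mild acid then hydrolyses the enol ether to the C17 ketone.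

Step 4
Reactants: 6 cis-fused keto lactone
Product: 7 spiro-epoxy lactone (C19 equatorial and oxygen axial on C17)
Conditions: Me3S(O)I, NaH, DMSO, rt
Reagents that add atoms: trimethylsulfoxonium iodide, C[S+](C)(C)=O.[I-]
Why: Corey–Chaykovsky epoxidation: the ring sits in the chair with the C13–C6 bond axial and the C14 methyl equatorial, and the stabilised sulfoxonium ylide adds reversibly, so C19 ends equatorial and the oxygen axial as the target requires. The ketone should react well before the lactone.

Step 5
Reactants: 7 spiro-epoxy lactone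
Product: 9 diol lactone, via hydroxy acetate 8 (not isolated)
Conditions: CsOAc, DMF, 100 °C; then K2CO3, MeOH, 0 °C
Reagents that add atoms: cesium acetate, CC(=O)[O-].[Cs+]
Why: Carboxylate opening of a 1,1-disubstituted epoxide by SN2 attack at C19 leaves the C17–O bond and its configuration untouched. It avoids hydroxide, which would open the lactone and free an alkoxide near the epoxide; methanolysis then removes the acetate.

Step 6
Reactants: 9 diol lactone
Product: 10 acetonide lactone
Conditions: Me2C(OMe)2, PPTS (cat.), acetone, rt
Reagents that add atoms: 2,2-dimethoxypropane, COC(C)(C)OC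
Why: Acetal exchange on the only 1,2-diol gives the spiro acetonide that protects C17/C19 up to the last but one step.

Step 7
Reactants: 10 acetonide lactone
Product: 12 alkynol with C6≡C8 on C13 and a free (S) carbinol on the C22 branch, via lactol 11 (not isolated)
Conditions: i-Bu2AlH, CH2Cl2, −78 °C; then MeOH, K2CO3, MeC(O)C(N2)P(O)(OMe)2, −78 °C → rt
Reagents that add atoms: dimethyl (1-diazo-2-oxopropyl)phosphonate, CC(=O)C(=[N+]=[N-])P(=O)(OC)OC
Why: Partial lactone reduction followed by Seyferth–Gilbert homologation (Ohira–Bestmann variant) of the open hydroxy aldehyde turns the C6 carbonyl into the terminal alkyne. The closed cis-fused lactol is the resting form, which should limit enolisation at C13.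

Step 8
Reactants: 12 alkynol
Product: 13 alkyne bis-silyl ether
Conditions: t-BuMe2SiOTf, 2,6-lutidine, CH2Cl2, −78 → 0 °C
Reagents that add atoms: tert-butyldimethylsilyl trifluoromethanesulfonate, CC(C)(C)[Si](C)(C)OS(=O)(=O)C(F)(F)F
Why: Silylation of the secondary alcohol; both silyl ethers of the future glycol can later be removed together with fluoride.

Step 9
Reactants: 13 alkyne bis-silyl ether
Product: 14 ynone
Conditions: n-BuLi, THF, −78 °C; MeC(O)N(OMe)Me, −78 → 0 °C
Reagents that add atoms: N-methoxy-N-methylacetamide, CC(=O)N(C)OC
Why: Acylation of a lithium acetylide with a Weinreb amide stops at the ketone because of the stable chelated adduct.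

Step 10
Reactants: 14 ynone
Product: 15 (S)-propargylic alcohol
Conditions: RuCl[(S,S)-TsDPEN](p-cymene) (cat.), i-PrOH, rt
Reagents that add atoms: none
Why: Noyori asymmetric transfer hydrogenation of an alkynyl methyl ketone; the (S,S) catalyst should give the (S) carbinol under reagent control, far from the ring stereocentres.

Step 11
Reactants: 15 (S)-propargylic alcohol
Product: 16 (S,Z)-allylic alcohol with methyl C7 on C6
Conditions: MeMgBr (excess), Fe(acac)3 (cat.), THF, −20 → 0 °C; aq NH4Cl
Reagents that add atoms: methylmagnesium bromide, C[Mg]Br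
Why: Iron-catalysed, alkoxide-directed carbomagnesiation of a propargylic alcohol adds methyl to the distal carbon C6 and the metal to C8 in a syn fashion. Protonation then gives the Z trisubstituted alkene with C13 cis to the carbinol carbon.

Step 12
Reactants: 16 (S,Z)-allylic alcohol; 17 (R)-3-methylpentanoic acid
Product: 18 allylic (R)-3-methylpentanoate
Conditions: DCC, DMAP (cat.), CH2Cl2, 0 °C → rt
Reagents that add atoms: none
Why: Steglich esterification of a hindered secondary alcohol; the β-stereocentre of the acid cannot epimerise.

Step 13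
Reactants: 18 allylic (R)-3-methylpentanoate
Product: 21 carboxylic acid with C5 and C6 set and an E-propenyl group on C6, via silyl ketene acetal 19 (not isolated), via trimethylsilyl ester 20 (not isolated)
Conditions: LDA, THF, −78 °C; Me3SiCl, Et3N; −78 → 60 °C; then aq citric acid
Reagents that add atoms: none
Why: Ireland–Claisen rearrangement: LDA in THF should give the E-configured ketene acetal (sec-butyl cis to the allylic oxygen). In the chair transition state the carbinol methyl is equatorial and sec-butyl and C13 are trans-diaxial across the forming C5–C6 bond, so the (S) carbinol and the Z alkene translate into the required C5 and C6 configurations; C3 comes unchanged from 17.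

Step 14
Reactants: 21 carboxylic acid
Product: 22 methyl ketone (C25 acetyl)
Conditions: MeLi (excess), Et2O, 0 °C → rt; inverse quench into aq NH4Cl
Reagents that add atoms: methyllithium, [Li]C
Why: Methyllithium adds to the lithium carboxylate and stops at the dilithio gem-diolate; the ketone appears only on work-up, so C5 is not exposed to base as a ketone.

Step 15
Reactants: 22 methyl ketone
Product: 24 keto aldehyde with the C8 aldehyde on quaternary C6, via ozonide 23 (not isolated)
Conditions: O3, CH2Cl2, −78 °C; PPh3, −78 °C → rt
Reagents that add atoms: ozone, [O-][O+]=O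
Why: Ozonolysis of the only alkene with reductive work-up; the new aldehyde is non-enolisable.

Step 16
Reactants: 24 keto aldehyde
Product: 25 aldoxime
Conditions: NH2OH·HCl, NaOAc, EtOH, rt
Reagents that add atoms: hydroxylamine hydrochloride, NO.Cl
Why: Oxime condensation should prefer the aldehyde to the acetyl group, which is flanked by the tertiary C5 and reacts more slowly.

Step 17
Reactants: 25 aldoxime; 26 ethylene
Product: 29 isoxazoline bis-silyl ether, via hydroximoyl chloride 27 (not isolated), via nitrile oxide 28 (not isolated)
Conditions: NCS, DMF, rt; then ethylene (5 bar), Et3N (slow addition), CH2Cl2, rt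
Reagents that add atoms: none
Why: Huisgen 1,3-dipolar cycloaddition of a nitrile oxide to an alkene; a nitrile oxide on a quaternary carbon dimerises slowly, which leaves time for addition to ethylene. The ring masks the C8 ketone and the C11 hydroxyl.

Step 18
Reactants: 29 isoxazoline bis-silyl ether
Product: 30 isoxazoline diol
Conditions: n-Bu4NF, AcOH, THF, rt → 40 °C
Reagents that add atoms: none
Why: Buffered fluoride removes both silyl ethers; acetonide, isoxazoline and C5 are not affected at this basicity.

Step 19
Reactants: 30 isoxazoline diol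
Product: 31 keto aldehyde with isoxazoline and acetonide (precursor of the key step)
Conditions: NaIO4, THF/pH 7 buffer, 0 °C
Reagents that add atoms: none
Why: Malaprade glycol cleavage frees the C23 aldehyde under neutral conditions, so the cis C22 centre next to it is not exposed to acid or base. The crude aldehyde goes straight into the next step.

Step 20
Reactants: 31 keto aldehyde with isoxazoline and acetonide
Product: 32 decalin α-ketol with isoxazoline and acetonide
Conditions: (5aR,10bS)-2-(pentafluorophenyl)-5a,10b-dihydro-4H,6H-indeno[2,1-b][1,2,4]triazolo[4,3-d][1,4]oxazin-2-ium tetrafluoroborate or its enantiomer (20 mol %), Et3N (20 mol %), toluene, rt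
Reagents that add atoms: none
Why: The free carbene adds to the C23 aldehyde and proton transfer gives the enaminol, an acyl anion equivalent. Its C23 attacks the acetyl carbon C25 in a 6-exo-trig closure of ring A, and loss of the carbene restores the C23 ketone beside the new tertiary alcohol. The closest known reaction type is the carbene-catalysed intramolecular aldehyde–ketone crossed benzoin. The only new stereocentre, C25, is controlled by the chiral aminoindanol backbone of the catalyst, which orients the hydrogen-bonded enaminol toward one face of the acetyl group; the antipode matched with C5 and C6 is used, so that methyl ends cis to sec-butyl. The step needs chemoselectivity (one donor, one acceptor), which the isoxazoline secures by hiding the C8 ketone that would otherwise offer a five-membered closure. It also needs configurational stability at C22 and C5, which a weak amine base and a neutral aldehyde release should secure.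

Step 21
Reactants: 32 decalin α-ketol with isoxazoline and acetonide
Product: 33 isoxazoline triol
Conditions: AcOH/H2O (4:1), 40 °C
Reagents that add atoms: none
Why: Mild acetal hydrolysis; done before the N–O cleavage so that the β-hydroxy ketone never meets acid.

Step 22
Reactants: 33 isoxazoline triol
Product: 35 CNP0112523.4, via hydroxy imine 34 (not isolated)
Conditions: Raney Ni, H2 (1 atm), B(OH)3, MeOH/H2O (5:1), rt
Reagents that add atoms: water, O
Why: Hydrogenolysis of the isoxazoline N–O bond and boric-acid-buffered hydrolysis of the imine give the β-hydroxy ketone; the hindered C23 ketone and the α-ketol should survive these near-neutral conditions.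

Compound list

1 | (S)-5-(hydroxymethyl)furan-2(5H)-one | O=C1C=C[C@@H](CO)O1 | starting material
2 | (S)-5-[(triisopropylsilyloxy)methyl]furan-2(5H)-one | O=C1C=C[C@@H](CO[Si](C(C)C)(C(C)C)C(C)C)O1 | intermediate
3 | (E)-pent-3-en-2-one | C/C=C/C(C)=O | starting material
4 | (E)-2-(tert-butyldimethylsilyloxy)penta-1,3-diene | C/C=C/C(=C)O[Si](C)(C)C(C)(C)C | intermediate
5 | endo cycloadduct, cis-fused lactone with C16=C17 silyl enol ether | O=C1[C@@H]2[C@H](C)C=C(O[Si](C)(C)C(C)(C)C)C[C@@H]2[C@@H](CO[Si](C(C)C)(C(C)C)C(C)C)O1 | intermediate
6 | cis-fused keto lactone (C17 ketone, C14 methyl cis to C6 and C23, silyloxymethyl anti to ring B) | O=C1[C@@H]2[C@H](C)CC(=O)C[C@@H]2[C@@H](CO[Si](C(C)C)(C(C)C)C(C)C)O1 | intermediate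
7 | spiro-epoxy lactone (C19 equatorial, oxygen axial on C17) | O=C1[C@@H]2[C@H](C)C[C@]3(CO3)C[C@@H]2[C@@H](CO[Si](C(C)C)(C(C)C)C(C)C)O1 | intermediate
8 | C17 tertiary alcohol with C19 acetate | O=C1[C@@H]2[C@H](C)C[C@](O)(COC(C)=O)C[C@@H]2[C@@H](CO[Si](C(C)C)(C(C)C)C(C)C)O1 | intermediate
9 | diol lactone | O=C1[C@@H]2[C@H](C)C[C@](O)(CO)C[C@@H]2[C@@H](CO[Si](C(C)C)(C(C)C)C(C)C)O1 | intermediate
10 | acetonide lactone | O=C1[C@@H]2[C@H](C)C[C@]3(COC(C)(C)O3)C[C@@H]2[C@@H](CO[Si](C(C)C)(C(C)C)C(C)C)O1 | intermediate
11 | lactol (mixture at the hemiacetal carbon) | OC1[C@@H]2[C@H](C)C[C@]3(COC(C)(C)O3)C[C@@H]2[C@@H](CO[Si](C(C)C)(C(C)C)C(C)C)O1 | intermediate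
12 | alkynol, terminal alkyne on C13 and (S) carbinol on the C22 branch | C#C[C@@H]1[C@H](C)C[C@]2(COC(C)(C)O2)C[C@@H]1[C@H](O)CO[Si](C(C)C)(C(C)C)C(C)C | intermediate
13 | alkyne bis-silyl ether | C#C[C@@H]1[C@H](C)C[C@]2(COC(C)(C)O2)C[C@@H]1[C@H](O[Si](C)(C)C(C)(C)C)CO[Si](C(C)C)(C(C)C)C(C)C | intermediate
14 | ynone | CC(=O)C#C[C@@H]1[C@H](C)C[C@]2(COC(C)(C)O2)C[C@@H]1[C@H](O[Si](C)(C)C(C)(C)C)CO[Si](C(C)C)(C(C)C)C(C)C | intermediate
15 | (S)-propargylic alcohol | C[C@H](O)C#C[C@@H]1[C@H](C)C[C@]2(COC(C)(C)O2)C[C@@H]1[C@H](O[Si](C)(C)C(C)(C)C)CO[Si](C(C)C)(C(C)C)C(C)C | intermediate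
16 | (S,Z)-allylic alcohol, C13 cis to the carbinol carbon | C[C@H](O)/C=C(/C)[C@@H]1[C@H](C)C[C@]2(COC(C)(C)O2)C[C@@H]1[C@H](O[Si](C)(C)C(C)(C)C)CO[Si](C(C)C)(C(C)C)C(C)C | intermediate
17 | (R)-3-methylpentanoic acid | CC[C@@H](C)CC(=O)O | starting material
18 | allylic (R)-3-methylpentanoate | CC[C@@H](C)CC(=O)O[C@@H](C)/C=C(/C)[C@@H]1[C@H](C)C[C@]2(COC(C)(C)O2)C[C@@H]1[C@H](O[Si](C)(C)C(C)(C)C)CO[Si](C(C)C)(C(C)C)C(C)C | intermediate
19 | (E)-trimethylsilyl ketene acetal, sec-butyl cis to the allylic oxygen | CC[C@@H](C)/C=C(/O[Si](C)(C)C)O[C@@H](C)/C=C(/C)[C@@H]1[C@H](C)C[C@]2(COC(C)(C)O2)C[C@@H]1[C@H](O[Si](C)(C)C(C)(C)C)CO[Si](C(C)C)(C(C)C)C(C)C | intermediate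
20 | rearranged trimethylsilyl ester | CC[C@@H](C)[C@@H](C(=O)O[Si](C)(C)C)[C@](C)(/C=C/C)[C@@H]1[C@H](C)C[C@]2(COC(C)(C)O2)C[C@@H]1[C@H](O[Si](C)(C)C(C)(C)C)CO[Si](C(C)C)(C(C)C)C(C)C | intermediate
21 | carboxylic acid with C5 and C6 set, E-propenyl on C6 | CC[C@@H](C)[C@@H](C(=O)O)[C@](C)(/C=C/C)[C@@H]1[C@H](C)C[C@]2(COC(C)(C)O2)C[C@@H]1[C@H](O[Si](C)(C)C(C)(C)C)CO[Si](C(C)C)(C(C)C)C(C)C | intermediate
22 | methyl ketone | CC[C@@H](C)[C@@H](C(C)=O)[C@](C)(/C=C/C)[C@@H]1[C@H](C)C[C@]2(COC(C)(C)O2)C[C@@H]1[C@H](O[Si](C)(C)C(C)(C)C)CO[Si](C(C)C)(C(C)C)C(C)C | intermediate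
23 | ozonide (1,2,4-trioxolane on C6) | CC[C@@H](C)[C@@H](C(C)=O)[C@](C)(C1OOC(C)O1)[C@@H]2[C@H](C)C[C@]3(COC(C)(C)O3)C[C@@H]2[C@H](O[Si](C)(C)C(C)(C)C)CO[Si](C(C)C)(C(C)C)C(C)C | intermediate
24 | keto aldehyde, C8 aldehyde on C6 | CC[C@@H](C)[C@@H](C(C)=O)[C@](C)(C=O)[C@@H]1[C@H](C)C[C@]2(COC(C)(C)O2)C[C@@H]1[C@H](O[Si](C)(C)C(C)(C)C)CO[Si](C(C)C)(C(C)C)C(C)C | intermediate
25 | (E)-aldoxime | CC[C@@H](C)[C@@H](C(C)=O)[C@](C)(/C=N/O)[C@@H]1[C@H](C)C[C@]2(COC(C)(C)O2)C[C@@H]1[C@H](O[Si](C)(C)C(C)(C)C)CO[Si](C(C)C)(C(C)C)C(C)C | intermediate
26 | ethylene | C=C | starting material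
27 | hydroximoyl chloride | CC[C@@H](C)[C@@H](C(C)=O)[C@](C)(C(Cl)=NO)[C@@H]1[C@H](C)C[C@]2(COC(C)(C)O2)C[C@@H]1[C@H](O[Si](C)(C)C(C)(C)C)CO[Si](C(C)C)(C(C)C)C(C)C | intermediate
28 | nitrile oxide | CC[C@@H](C)[C@@H](C(C)=O)[C@](C)(C#[N+][O-])[C@@H]1[C@H](C)C[C@]2(COC(C)(C)O2)C[C@@H]1[C@H](O[Si](C)(C)C(C)(C)C)CO[Si](C(C)C)(C(C)C)C(C)C | intermediate
29 | isoxazoline bis-silyl ether | CC[C@@H](C)[C@@H](C(C)=O)[C@](C)(C1=NOCC1)[C@@H]2[C@H](C)C[C@]3(COC(C)(C)O3)C[C@@H]2[C@H](O[Si](C)(C)C(C)(C)C)CO[Si](C(C)C)(C(C)C)C(C)C | intermediate
30 | isoxazoline diol | CC[C@@H](C)[C@@H](C(C)=O)[C@](C)(C1=NOCC1)[C@@H]2[C@H](C)C[C@]3(COC(C)(C)O3)C[C@@H]2[C@H](O)CO | intermediate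
31 | keto aldehyde with isoxazoline and acetonide | CC[C@@H](C)[C@@H](C(C)=O)[C@](C)(C1=NOCC1)[C@@H]2[C@H](C)C[C@]3(COC(C)(C)O3)C[C@@H]2C=O | intermediate
32 | decalin α-ketol with isoxazoline and acetonide | CC[C@@H](C)[C@@H]1[C@](C)(C2=NOCC2)[C@@H]3[C@H](C)C[C@]4(COC(C)(C)O4)C[C@@H]3C(=O)[C@@]1(C)O | intermediate
33 | isoxazoline triol | CC[C@@H](C)[C@@H]1[C@](C)(C2=NOCC2)[C@@H]3[C@H](C)C[C@](O)(CO)C[C@@H]3C(=O)[C@@]1(C)O | intermediate
34 | β-hydroxy imine at C8 | CC[C@@H](C)[C@@H]1[C@](C)(C(=N)CCO)[C@@H]2[C@H](C)C[C@](O)(CO)C[C@@H]2C(=O)[C@@]1(C)O | intermediate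
35 | CNP0112523.4 | CC[C@@H](C)[C@@H]1[C@](C)(C(=O)CCO)[C@@H]2[C@H](C)C[C@](O)(CO)C[C@@H]2C(=O)[C@@]1(C)O | target

Total step count: 22. Longest linear sequence: 21 (steps 1 and 3 to 22).

Least certain steps

Step 20 (key step). The likely failure is poor facial discrimination at the acetyl carbonyl, because both chair-like closures are strained and the substrate bias may oppose the catalyst. Slow carbene addition to the hindered aldehyde would also leave time for base-mediated epimerisation at C22. Fallback: from 31, reductive pinacol cyclisation with SmI2 (divalent samarium, two equivalents, THF, t-BuOH, −78 °C, so that the N–O bond is spared) would give the ring A diol F1. Oxidation of its secondary C23 alcohol (SO3·pyridine, DMSO, i-Pr2NEt) returns to 32.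

Step 13. The likely failure is steric retardation of the [3,3] shift at the crowded C5–C6 bond, so that the ketene acetal decomposes, or leakage through the other ketene acetal geometry, which would give the C5 epimer. Fallback: the bond formation is split in two. From 16, a Johnson–Claisen rearrangement with triethyl orthoacetate (EtCO2H cat., 140 °C) would give the ethyl ester F2 with C6 set by the same chirality transfer. Saponification (LiOH) would give the acid F3, and esterification with (Z)-but-2-en-1-ol (DCC, DMAP) the (Z)-but-2-enyl ester F4. An Ireland–Claisen rearrangement (LDA, THF, Me3SiCl) would then join C5 to C3 and give the vinyl acid F5. Selective hydrogenation of the vinyl group (H2, RhCl(PPh3)3) returns to 21. In this variant the face of C5 rests on the adjacent quaternary centre, which is why it is the fallback and not the plan.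

Step 11. The likely failure is slow carbometalation at an alkyne flanked by the crowded C13, with reduction or loss of regiocontrol as competing processes. Fallback: from 14, conjugate syn addition of Me2CuLi (THF, −78 °C, cold quench) would give the (Z)-enone F6. Enantioselective reduction with (R)-2-methyl-CBS-oxazaborolidine and BH3·SMe2 returns to 16.

Step 3. The likely failure is incomplete endo selectivity or low reactivity of the γ-substituted butenolide at the temperature the diene tolerates. Fallback: from 2 and 3, an anionic double Michael annulation (cross-conjugated lithium dienolate of 3 from LDA, THF, −78 °C → rt) would build the same ring stepwise and return to 6; no compound outside the list arises (F0).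

Step 7. The likely failure is enolisation of the open hydroxy aldehyde in basic methanol, which would epimerise C13 to the more stable trans arrangement before homologation. Fallback: from 10, the lactol 11 is isolated after the hydride reduction and treated with lithiated trimethylsilyldiazomethane (THF, −78 °C), an irreversible low-temperature Colvin homologation without an equilibrating base, which returns to 12; no compound outside the list arises (F0).

Further compounds

F1 | step 20 | ring A diol from pinacol closure (C23 carbinol, configuration immaterial) | CC[C@@H](C)[C@@H]1[C@](C)(C2=NOCC2)[C@@H]3[C@H](C)C[C@]4(COC(C)(C)O4)C[C@@H]3C(O)[C@@]1(C)O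
F2 | step 13 | ethyl ester from Johnson–Claisen rearrangement | CCOC(=O)C[C@](C)(/C=C/C)[C@@H]1[C@H](C)C[C@]2(COC(C)(C)O2)C[C@@H]1[C@H](O[Si](C)(C)C(C)(C)C)CO[Si](C(C)C)(C(C)C)C(C)C
F3 | step 13 | acid from saponification | OC(=O)C[C@](C)(/C=C/C)[C@@H]1[C@H](C)C[C@]2(COC(C)(C)O2)C[C@@H]1[C@H](O[Si](C)(C)C(C)(C)C)CO[Si](C(C)C)(C(C)C)C(C)C
F4 | step 13 | (Z)-but-2-enyl ester | C/C=C\COC(=O)C[C@](C)(/C=C/C)[C@@H]1[C@H](C)C[C@]2(COC(C)(C)O2)C[C@@H]1[C@H](O[Si](C)(C)C(C)(C)C)CO[Si](C(C)C)(C(C)C)C(C)C
F5 | step 13 | vinyl acid with C3 and C5 set | C=C[C@@H](C)[C@@H](C(O)=O)[C@](C)(/C=C/C)[C@@H]1[C@H](C)C[C@]2(COC(C)(C)O2)C[C@@H]1[C@H](O[Si](C)(C)C(C)(C)C)CO[Si](C(C)C)(C(C)C)C(C)C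
F6 | step 11 | (Z)-enone, C13 cis to the acetyl group | CC(=O)/C=C(/C)[C@@H]1[C@H](C)C[C@]2(COC(C)(C)O2)C[C@@H]1[C@H](O[Si](C)(C)C(C)(C)C)CO[Si](C(C)C)(C(C)C)C(C)C
F0 | step 3 | none | none
F0 | step 7 | none | none
A1 | alternative 1 | 1-alkenyl hexahydroisochromene enol ether (E alkenyl group anti to ring B) | CC[C@@H](C)/C=C(\C)[C@H]1OC(CCO[Si](C)(C)C(C)(C)C)=C(C)[C@@H]2[C@H](C)C[C@]3(COC(C)(C)O3)C[C@@H]21
A2 | alternative 1 | cis-decalin with C23=C25 alkene, quaternary C6 and C8 ketone | CC[C@@H](C)[C@@H]1[C@](C)(C(=O)CCO[Si](C)(C)C(C)(C)C)[C@@H]2[C@H](C)C[C@]3(COC(C)(C)O3)C[C@@H]2C=C1C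
A3 | alternative 2 | 2-methyl-1,4-benzoquinone | CC1=CC(=O)C=CC1=O
A4 | alternative 2 | (E)-2-(triisopropylsilyloxy)penta-1,3-diene | C/C=C/C(=C)O[Si](C(C)C)(C(C)C)C(C)C
A5 | alternative 2 | cis-fused enedione with C17 silyl enol ether | O=C1[C@@H]2[C@H](C)C=C(O[Si](C(C)C)(C(C)C)C(C)C)C[C@@H]2C(=O)C(C)=C1
A6 | alternative 3 | enol triflate with acrylate acceptor | CC[C@@H](C)[C@H](C(=C)C(=O)OC)[C@](C)(O[Si](CC)(CC)CC)C(=O)C1=C(OS(=O)(=O)C(F)(F)F)[C@H](C)C[C@]2(COC(C)(C)O2)C1
A7 | alternative 3 | bicyclic enone with quaternary C6 carrying methyl and ester | CC[C@@H](C)[C@@H]1[C@](C)(C(=O)OC)C2=C(C(=O)[C@@]1(C)O[Si](CC)(CC)CC)C[C@@]3(COC(C)(C)O3)C[C@H]2C
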